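**Plan**
1. Cuts: once the temporary groups are restored, only two ring bonds are cut, C4–C5 and C6–C1. Target ring numbering: C1 = CHOBz next to CHOH, C2=C3, C4 = CHOBz next to the quaternary carbon, C5 = C(OH)CH2OH, C6 = CHOH. This retro-Diels–Alder cut gives a C4 diene that keeps both benzoates and a C3 enediol-type dienophile.
2. Enabling feature: the only C=C of the six-membered carbocycle (C2=C3) lies opposite the C5–C6 bond, and both allylic carbons carry oxygen. The four oxygens on C1, C4, C5 and C6 all stand on one ring face, which is the imprint of a suprafacial addition of an (E,E)-1,4-dioxygenated butadiene to a (Z)-1,2-dioxygenated alkene.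
3. Diene arm (2 steps): cross-metathesis and dienol benzoylation give (1E,3E)-1,4-dibenzoyloxybutadiene.
4. Dienophile arm (3 steps): O-acetyl-L-serine is converted to the hydroxy acid and then to the cis-2-tert-butyl-1,3-dioxolan-4-one. This temporary ring holds the future CH2OH carbon at the carboxyl level as activator. Bromination and dehydrobromination then give the (Z)-acetoxymethylidene lactone.
5. The carbocycle, the only ring of the target, arises in the cycloaddition. The helpers then leave in this order: acetal ring (hydrolysis), acid oxidation level (borane), acetyl group (acid methanolysis).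
6. Stereochemistry: L-serine sets the acetal carbon, and the tert-butyl group on that carbon sets the absolute sense of all four ring stereocentres. Diene and dienophile geometry together with the lactone-exo transition state set their relative configuration.

Key step: step 6

Remark: the dioxolanone ring is numbered O1, C2 (acetal carbon), O3, C4 (C=O), C5. All four starting materials are taken as catalogue compounds, with O-acetyl-L-serine used as the free amino acid.

**Step 1**
Reactants: 1 allyl benzoate; 2 (E)-crotonaldehyde
Product: 3 (E)-4-oxobut-2-en-1-yl benzoate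
Conditions: second-generation Hoveyda–Grubbs catalyst RuCl2(H2IMes)(=CH-C6H4-2-O-i-Pr) (cat.), 2 in excess, CH2Cl2, 40 °C
Reagents that add atoms: none
Why: Olefin cross-metathesis of a terminal allyl ester with an electron-poor enal is a well-precedented selective pairing that should give the E-enal while propene escapes as a gas.

**Step 2**
Reactants: 3 (E)-4-oxobut-2-en-1-yl benzoate
Product: 4 (1E,3E)-buta-1,3-diene-1,4-diyl dibenzoate
Conditions: BzCl, Et3N, DMAP (cat.), toluene, 80 °C; then I2 (cat.), toluene, rt; recrystallisation
Reagents that add atoms: benzoyl chloride, O=C(Cl)c1ccccc1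
Why: Dienol ester formation (γ-deprotonation of the enal, eased by the γ-benzoyloxy group, then O-acylation of the extended enolate) from the s-trans enal should give the 1E bond, and iodine-catalysed equilibration with crystallisation should secure the all-E isomer.

**Step 3**
Reactants: 5 O-acetyl-L-serine
Product: 6 (2S)-3-acetoxy-2-hydroxypropanoic acid
Conditions: NaNO2, 1 M H2SO4, H2O, 0 °C → rt; continuous extraction with EtOAc
Reagents that add atoms: water, O
Why: Nitrous acid deamination of an α-amino acid proceeds with net retention through the α-lactone (double inversion), so the S configuration should be kept, and the primary acetate tolerates cold dilute acid.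

**Step 4**
Reactants: 6 (2S)-3-acetoxy-2-hydroxypropanoic acid; 7 pivalaldehyde
Product: 8 (2S,5S)-5-(acetoxymethyl)-2-tert-butyl-1,3-dioxolan-4-one (cis)
Conditions: p-TsOH·H2O (cat.), H2SO4 (cat.), pentane, reflux, Dean–Stark trap; purification to the pure cis isomer
Reagents that add atoms: none
Why: Acid-catalysed acetalisation of an α-hydroxy acid with water removal gives the dioxolanone with the new acetal carbon C2 set cis to the C5 side chain under thermodynamic control (self-regeneration-of-stereocentres principle), and the trans isomer must be removed completely because it would lead to the enantiomeric dienophile.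

**Step 5**
Reactants: 8 (2S,5S)-5-(acetoxymethyl)-2-tert-butyl-1,3-dioxolan-4-one
Product: 10 (2S,5Z)-5-(acetoxymethylidene)-2-tert-butyl-1,3-dioxolan-4-one, via C5 bromide 9 (not isolated)
Conditions: NBS, AIBN (cat.), PhCF3, reflux; cool, then Et3N, 0 °C → rt
Reagents that add atoms: N-bromosuccinimide, O=C1CCC(=O)N1Br (its bromine stands in 9 only and leaves again in the second stage)
Why: Wohl–Ziegler bromination should attack the captodative C5–H from the face opposite tert-butyl, and E2 loss of HBr then gives the exocyclic enol acetate, expected as the Z isomer (OAc syn to ring O1, anti to the lactone C=O) because amine-mediated addition–elimination can equilibrate towards this less dipole-strained form, with C2 left as the only stereocentre.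

**Step 6**
Reactants: 4 (1E,3E)-buta-1,3-diene-1,4-diyl dibenzoate; 10 (2S,5Z)-5-(acetoxymethylidene)-2-tert-butyl-1,3-dioxolan-4-one
Product: 11 (2S,5S,6S,9R,10R)-10-acetoxy-2-tert-butyl-4-oxo-1,3-dioxaspiro[4.5]dec-7-ene-6,9-diyl dibenzoate (all four oxygens on the carbocycle on one face, lactone carbonyl carbon on the other, tert-butyl on the side of the dioxolanone that faces C10)
Conditions: 4 (1.5 equiv), toluene (concentrated), BHT (cat.), sealed tube, 120 °C
Reagents that add atoms: none
Why: A concerted, asynchronous suprafacial [4π+2π] cycloaddition of the s-cis (E,E)-diene (HOMO raised by two acyloxy donors) onto the exocyclic C=C of 10 (LUMO lowered by the lactone carbonyl held s-cis in the five-membered ring) makes the bonds C4–C5 and C6–C1 of the target ring in one event. The closest known reaction types are the exo- and face-selective Diels–Alder additions of 2-tert-butyl-5-methylidene- and 5-ylidene-1,3-dioxolan-4-ones to acyclic dienes, and the all-cis adducts of (E,E)-1,4-diacyloxybutadienes with cyclic enediol carbonates. The only ring closed is the cyclohexene, formed by intermolecular six-centre cycloaddition as a spiro ring on dioxolanone C5, and its C2=C3 double bond comes from the central bond of the diene. C1 and C4 become cis because both benzoyloxy groups are outside (E) substituents, C5 and C6 keep the syn O/O relation of the Z-enol acetate, and the lactone-exo transition state (ring O1 and OAc under the diene, C=O pointing away, as is typical of s-cis-locked α-oxy enoates) should put both pairs on the same face. The absolute sense is controlled by the acetal carbon, since tert-butyl blocks one π face and the outside benzoyloxy group of the incoming diene must pass over the dioxolanone ring, so addition to the face bearing the acetal H of the 2S lactone should give the configuration of the target at all four centres. The step needs exo/endo and facial selectivity but no regioselectivity because the diene is the same from both ends, and diene isomers that contain a Z bond cannot reach the s-cis form and stay out of the reaction.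

**Step 7**
Reactants: 11 spiro-dioxolanone cycloadduct
Product: 12 (1S,2S,5R,6R)-6-acetoxy-2,5-bis(benzoyloxy)-1-hydroxycyclohex-3-ene-1-carboxylic acid
Conditions: TFA–H2O (9:1), 0 °C → rt
Reagents that add atoms: none
Why: Acid-catalysed acylal hydrolysis should be selective because loss of the carboxylate from protonated C2 gives an oxocarbenium ion that water traps, so pivalaldehyde (carrying the oxygen of water) is expelled and the tertiary OH and CO2H appear without touching a stereocentre, the acetate or the benzoates.

**Step 8**
Reactants: 12 hydroxy acid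
Product: 13 (1R,4S,5S,6R)-6-acetoxy-5-hydroxy-5-(hydroxymethyl)cyclohex-2-ene-1,4-diyl dibenzoate
Conditions: BH3·THF, THF, 0 °C → rt; then MeOH, evaporation
Reagents that add atoms: none
Why: Borane reduction of a carboxylic acid runs through the acyloxyborane (here a cyclic one with the neighbouring tertiary OH) and is much faster than attack on esters, while the ring alkene is deactivated by its two allylic benzoyloxy groups and no stereocentre is involved.

**Step 9**
Reactants: 13 monoacetate
Product: 14 (1R,4S,5R,6R)-5,6-dihydroxy-5-(hydroxymethyl)cyclohex-2-ene-1,4-diyl dibenzoate (target)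
Conditions: HCl (dilute, methanolic), MeOH–CH2Cl2, 0 °C → rt; solid NaHCO3, filtration
Reagents that add atoms: none
Why: Acid-catalysed methanolysis (transesterification) removes O-acetyl groups selectively in the presence of the less electrophilic conjugated O-benzoyl groups, and acid rather than base should keep acyl migration among the cis hydroxyls slow.

**Compound list**
1 | allyl benzoate | C=CCOC(=O)c1ccccc1 | starting material
2 | (E)-crotonaldehyde | C/C=C/C=O | starting material
3 | (E)-4-oxobut-2-en-1-yl benzoate | O=C/C=C/COC(=O)c1ccccc1 | intermediate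
4 | (1E,3E)-buta-1,3-diene-1,4-diyl dibenzoate | O=C(O/C=C/C=C/OC(=O)c1ccccc1)c1ccccc1 | intermediate
5 | O-acetyl-L-serine | CC(=O)OC[C@H](N)C(=O)O | starting material
6 | (2S)-3-acetoxy-2-hydroxypropanoic acid | CC(=O)OC[C@H](O)C(=O)O | intermediate
7 | pivalaldehyde | CC(C)(C)C=O | starting material
8 | (2S,5S)-5-(acetoxymethyl)-2-tert-butyl-1,3-dioxolan-4-one (cis) | CC(=O)OC[C@@H]1O[C@H](C(C)(C)C)OC1=O | intermediate
9 | 5-bromo derivative of 8 (Br on the face opposite tert-butyl, acetal carbon spatially unchanged) | CC(=O)OC[C@]1(Br)O[C@H](C(C)(C)C)OC1=O | intermediate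
10 | (2S,5Z)-5-(acetoxymethylidene)-2-tert-butyl-1,3-dioxolan-4-one | CC(=O)O/C=C1\O[C@H](C(C)(C)C)OC1=O | intermediate
11 | (2S,5S,6S,9R,10R)-10-acetoxy-2-tert-butyl-4-oxo-1,3-dioxaspiro[4.5]dec-7-ene-6,9-diyl dibenzoate | O=C(O[C@H]1C=C[C@@H](OC(=O)c2ccccc2)[C@@H](OC(C)=O)[C@@]13O[C@H](C(C)(C)C)OC3=O)c1ccccc1 | intermediate
12 | (1S,2S,5R,6R)-6-acetoxy-2,5-bis(benzoyloxy)-1-hydroxycyclohex-3-ene-1-carboxylic acid | O=C(O[C@H]1C=C[C@@H](OC(=O)c2ccccc2)[C@@H](OC(C)=O)[C@]1(O)C(=O)O)c1ccccc1 | intermediate
13 | (1R,4S,5S,6R)-6-acetoxy-5-hydroxy-5-(hydroxymethyl)cyclohex-2-ene-1,4-diyl dibenzoate | O=C(O[C@H]1C=C[C@@H](OC(=O)c2ccccc2)[C@@H](OC(C)=O)[C@]1(O)CO)c1ccccc1 | intermediate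
14 | (1R,4S,5R,6R)-5,6-dihydroxy-5-(hydroxymethyl)cyclohex-2-ene-1,4-diyl dibenzoate | O=C(O[C@H]1C=C[C@@H](OC(=O)c2ccccc2)[C@@H](O)[C@]1(O)CO)c1ccccc1 | target

Total step count: 9. Longest linear sequence: 7 (steps 3, 4, 5, 6, 7, 8, 9).

**Steps most likely to fail**

Step 6. The cycloaddition of a trisubstituted captodative alkene with a diene substituted at both termini may be slow. Thermal scrambling of the enol acetate geometry and an insufficient preference for the lactone-exo approach could then compete. The fallback raises the diene HOMO instead of the temperature. It sets out from 10 and comes back at 11.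
- But-2-yne-1,4-diol is alkylated with 4-methoxybenzyl chloride (NaH, DMF) to 1,4-bis[(4-methoxybenzyl)oxy]but-2-yne F1.
- Base-mediated prototropic isomerisation (KOt-Bu, THF) followed by iodine equilibration gives (1E,3E)-1,4-bis[(4-methoxybenzyl)oxy]buta-1,3-diene F2.
- This much more electron-rich diene should add to 10 at lower temperature, through an earlier transition state, to give the bis(4-methoxybenzyl) ether cycloadduct F3.
- Oxidative ether cleavage (DDQ, CH2Cl2–H2O) gives the allylic diol F4, and BzCl in pyridine converts it into 11.

Step 5. Hydrogen abstraction may occur at the acetal C–H or at the CH2OAc group. The acetoxy group may undergo an ionic 1,2-shift in the tertiary bromide, or the elimination may show poor control of alkene geometry. The fallback replaces the radical route by an oxidation and enol acylation route. It sets out from pivalaldehyde 7, with commercial O-benzyl-L-serine in place of 5, and comes back at 10.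
- The amino acid is deaminated as in step 3 to (2S)-3-(benzyloxy)-2-hydroxypropanoic acid F5.
- F5 is condensed with 7 as in step 4 to (2S,5S)-5-[(benzyloxy)methyl]-2-tert-butyl-1,3-dioxolan-4-one F6.
- Hydrogenolysis (H2, Pd/C, EtOAc) gives (2S,5S)-2-tert-butyl-5-(hydroxymethyl)-1,3-dioxolan-4-one F7.
- Swern oxidation gives the formyl lactone, which should rest as its enol (2S)-2-tert-butyl-5-(hydroxymethylidene)-1,3-dioxolan-4-one F8.
- O-acetylation (Ac2O, Et3N, DMAP cat.) under equilibrating conditions gives 10.

Step 8. Hydroboration of the ring alkene may compete because the hindered quaternary acid is reduced slowly, and excess borane may slowly attack the esters. The fallback uses carboxyl activation and borohydride, which leaves alkenes alone. It sets out from 12 and comes back at 13.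
- Isobutyl chloroformate and N-methylmorpholine (THF, −15 °C) convert 12 into the mixed carbonic anhydride F9.
- F9 is reduced at once with NaBH4 (THF–H2O, −15 → 0 °C, short contact) to 13.

**Further compounds**
F1 | step 6 | 1,4-bis[(4-methoxybenzyl)oxy]but-2-yne | COc1ccc(COCC#CCOCc2ccc(OC)cc2)cc1
F2 | step 6 | (1E,3E)-1,4-bis[(4-methoxybenzyl)oxy]buta-1,3-diene | COc1ccc(CO/C=C/C=C/OCc2ccc(OC)cc2)cc1
F3 | step 6 | (2S,5S,6S,9R,10R)-2-tert-butyl-6,9-bis[(4-methoxybenzyl)oxy]-4-oxo-1,3-dioxaspiro[4.5]dec-7-en-10-yl acetate | COc1ccc(CO[C@H]2C=C[C@@H](OCc3ccc(OC)cc3)[C@@H](OC(C)=O)[C@@]24O[C@H](C(C)(C)C)OC4=O)cc1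
F4 | step 6 | (2S,5S,6S,9R,10R)-2-tert-butyl-6,9-dihydroxy-4-oxo-1,3-dioxaspiro[4.5]dec-7-en-10-yl acetate | O[C@H]1C=C[C@@H](O)[C@@H](OC(C)=O)[C@@]12O[C@H](C(C)(C)C)OC2=O
F5 | step 5 | (2S)-3-(benzyloxy)-2-hydroxypropanoic acid | c1ccccc1COC[C@H](O)C(=O)O
F6 | step 5 | (2S,5S)-5-[(benzyloxy)methyl]-2-tert-butyl-1,3-dioxolan-4-one | c1ccccc1COC[C@@H]1O[C@H](C(C)(C)C)OC1=O
F7 | step 5 | (2S,5S)-2-tert-butyl-5-(hydroxymethyl)-1,3-dioxolan-4-one | OC[C@@H]1O[C@H](C(C)(C)C)OC1=O
F8 | step 5 | (2S)-2-tert-butyl-5-(hydroxymethylidene)-1,3-dioxolan-4-one (enol of the 5-carbaldehyde, alkene geometry labile) | OC=C1O[C@H](C(C)(C)C)OC1=O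
F9 | step 8 | mixed isobutyl carbonic anhydride of 12 | O=C(O[C@H]1C=C[C@@H](OC(=O)c2ccccc2)[C@@H](OC(C)=O)[C@]1(O)C(=O)OC(=O)OCC(C)C)c1ccccc1
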